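**Retrosynthetic overview**

1. The two acetates are put on last, onto (13S)-labd-7-ene-15,17-diol. Its C7=C8 double bond and C17 oxygen arise together from an exocyclic C8=C17 alkene by epoxidation and isomerisation of the 8α,17-epoxide to the allylic alcohol.
2. Key disconnection C12–C13: a C16 Grignard reagent (C12 nucleophile on the intact decalin) opens (S)-β-butyrolactone at its sp3 C–O carbon with inversion. This one step completes the C20 skeleton, sets C13 and leaves C15 as a carboxylic acid.
3. Enabling feature: the methyl-bearing stereocentre C13 stands 1,3 to the C15 oxygen, so C13, C14, C15 and that oxygen can be carried as a strained four-membered oxetan-2-one ring in which the C13–O bond is the leaving group.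
4. The C16 bromide comes from (+)-sclareolide (lactone reduction, exo-selective dehydration of the equatorial 8α-alcohol, Appel bromination); C5, C9 and C10 are never touched.
5. Ring order: rings A and B are bought with sclareolide and no carbocycle is formed. The oxetanone ring is opened in the key step; the only ring made on the way is the spiro-oxirane of step 8, opened again in step 9.

Key step: step 6

Remark: labdane numbering is used (C11 and C12 are the two CH2 groups on C9, C13 carries the side-chain methyl, C15 and C17 carry the acetates). The target is read as (5S,9R,10S,13S)-labd-7-ene-15,17-diyl diacetate, the ring configuration of natural (+)-sclareolide; (+)-sclareolide and (S)-β-butyrolactone are taken as commercial.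

**Route**

Step 1
Reactants: 1 (+)-sclareolide
Product: 2 13,14,15,16-tetranorlabdane-8α,12-diol
Conditions: LiAlH4, THF, 0 °C → reflux; then H2O, aq. NaOH
Reagents that add atoms: none
Why: LiAlH4 reduction of the γ-lactone to the 1,4-diol breaks no bond at C8, so the four stereocentres of 1 are carried over unchanged.

Step 2
Reactants: 2 13,14,15,16-tetranorlabdane-8α,12-diol
Product: 3 8α-hydroxy-13,14,15,16-tetranorlabdan-12-yl acetate
Conditions: Ac2O (1.5 equiv), pyridine, rt (no DMAP)
Reagents that add atoms: acetic anhydride, CC(=O)OC(C)=O
Why: Chemoselective O-acylation, in which only the primary 12-OH reacts and the tertiary 8α-OH stays free; the acetate also blocks the cyclodehydration to the tetrahydrofuran that the free 1,4-diol would undergo on activation.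

Step 3
Reactants: 3 8α-hydroxy-13,14,15,16-tetranorlabdan-12-yl acetate
Product: 5 13,14,15,16-tetranorlabd-8(17)-en-12-yl acetate, via 8α-chlorosulfite 4 (not isolated)
Conditions: SOCl2 (1.5 equiv), pyridine (5 equiv), CH2Cl2, −78 → −40 °C; chromatography on AgNO3-impregnated silica
Reagents that add atoms: none
Why: Dehydration by pyridine-mediated E2 elimination of the chlorosulfite, where the equatorial 8α C–O bond has only ring C–C bonds anti-periplanar to it while a hydrogen of the axial C17 methyl group can always take the anti position, so the exocyclic C8=C17 alkene should predominate; C8 stops being a stereocentre and C9 is untouched.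

Step 4
Reactants: 5 13,14,15,16-tetranorlabd-8(17)-en-12-yl acetate
Product: 6 13,14,15,16-tetranorlabd-8(17)-en-12-ol
Conditions: K2CO3 (0.2 equiv), MeOH, rt
Reagents that add atoms: none
Why: Base-catalysed transesterification (methanolysis) of the primary acetate touches neither the alkene nor any stereocentre.

Step 5
Reactants: 6 13,14,15,16-tetranorlabd-8(17)-en-12-ol
Product: 7 12-bromo-13,14,15,16-tetranorlabd-8(17)-ene
Conditions: CBr4 (1.3 equiv), PPh3 (1.4 equiv), CH2Cl2, 0 °C → rt
Reagents that add atoms: carbon tetrabromide, BrC(Br)(Br)Br
Why: Appel reaction, an SN2 displacement at the primary C12 under neutral conditions that spare the acid-sensitive exocyclic alkene.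

Step 6
Reactants: 7 12-bromo-13,14,15,16-tetranorlabd-8(17)-ene; 8 (S)-β-butyrolactone, (4S)-4-methyloxetan-2-one
Product: 11 (13S)-labd-8(17)-en-15-oic acid, via Grignard reagent 9 (not isolated), via trimethylsilyl ester 10 (not isolated)
Conditions: Mg (I2-activated), THF, 45 °C; the solution of 9 added slowly to 8 (1.5 equiv), CuBr·SMe2 (10 mol%), TMSCl (1.2 equiv), THF–Me2S, −50 → 0 °C; then 1 M HCl, 0 °C
Reagents that add atoms: none
Why: Grignard reagent 9 is transmetalated to an alkylcopper species that attacks the sp3 carbon C13 of the oxetan-2-one from the side opposite the ring C13–O bond (SN2-type oxidative addition to a trivalent copper alkyl, then reductive elimination), forming C12–C13 while the ring opens to a carboxylate that TMSCl traps as silyl ester 10; aqueous acid then frees acid 11. The closest known reaction type is the copper-catalysed SN2 (alkyl–oxygen) ring opening of β-lactones by Grignard reagents, which gives β-branched carboxylic acids with inversion at the β-carbon. No ring is closed; a four-membered ring is opened, and the release of its strain together with the carboxylate leaving group is what makes a secondary sp3 carbon a good electrophile. The new stereocentre C13 is fixed by the lactone: stereospecific inversion at the (S)-configured C–O carbon should give 13S (the descriptor stays S only because the priorities change). The step needs alkyl–oxygen cleavage to win over acyl–oxygen cleavage and over β-elimination to crotonate; the soft organocopper nucleophile, the low temperature, TMSCl, the slow addition of 9 to an excess of 8 and the primary, unhindered C12 (two CH2 groups away from ring B) are meant to secure this. One operation thus delivers all twenty skeletal carbons, the last stereocentre and C15 at the acid oxidation level.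

Step 7
Reactants: 11 (13S)-labd-8(17)-en-15-oic acid
Product: 12 (13S)-labd-8(17)-en-15-ol
Conditions: LiAlH4, THF, 0 °C → rt; then H2O, aq. NaOH
Reagents that add atoms: none
Why: LiAlH4 reduction of the carboxylic acid to the primary alcohol; C13 is β to the carbonyl and cannot epimerise, and the isolated alkene is inert to hydride.

Step 8
Reactants: 12 (13S)-labd-8(17)-en-15-ol
Product: 13 (13S)-8α,17-epoxylabdan-15-ol
Conditions: mCPBA (1.1 equiv), CH2Cl2, 0 °C
Reagents that add atoms: mCPBA (3-chloroperoxybenzoic acid), OOC(=O)c1cccc(Cl)c1
Why: Prilezhaev epoxidation of the only alkene, in which the peracid should approach C8=C17 from the equatorial α direction because the axial β direction is 1,3-diaxial to the C10 methyl group, giving the 8α,17-epoxide; since C8 returns to sp2 in step 9, a minor β-epoxide would converge on the same product.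

Step 9
Reactants: 13 (13S)-8α,17-epoxylabdan-15-ol
Product: 14 (13S)-labd-7-ene-15,17-diol
Conditions: Al(OiPr)3 (3 equiv), toluene, reflux; then 2 M aq. NaOH
Reagents that add atoms: none
Why: Aluminium-alkoxide-mediated isomerisation of an epoxide to an allylic alcohol (Lewis-acid activation of the oxirane oxygen with syn removal of a β-hydrogen), in which the secondary C7–H is accessible while the tertiary C9–H is shielded by the side chain and the angular methyl group, so the trisubstituted C7=C8 alkene and the primary C17 alcohol should form.

Step 10
Reactants: 14 (13S)-labd-7-ene-15,17-diol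
Product: 15 (13S)-labd-7-ene-15,17-diyl diacetate (CNP0294037.1)
Conditions: Ac2O (3 equiv), pyridine, DMAP (cat.), CH2Cl2, rt
Reagents that add atoms: acetic anhydride, CC(=O)OC(C)=O
Why: DMAP-catalysed acylation of the two primary alcohols, the only groups in 14 that react with Ac2O.

**Compound list**

1 | (+)-sclareolide, (3aR,5aS,9aS,9bR)-3a,6,6,9a-tetramethyldecahydronaphtho[2,1-b]furan-2(1H)-one | O=C1C[C@H]2[C@](C)(O1)CC[C@H]3C(C)(C)CCC[C@]23C | starting material
2 | 13,14,15,16-tetranorlabdane-8α,12-diol, (1R,2R,4aS,8aS)-1-(2-hydroxyethyl)-2,5,5,8a-tetramethyldecahydronaphthalen-2-ol | OCC[C@H]1[C@](C)(O)CC[C@H]2C(C)(C)CCC[C@]12C | intermediate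
3 | 8α-hydroxy-13,14,15,16-tetranorlabdan-12-yl acetate | CC(=O)OCC[C@H]1[C@](C)(O)CC[C@H]2C(C)(C)CCC[C@]12C | intermediate
4 | 8α-chlorosulfite of 3, formed in the flask | CC(=O)OCC[C@H]1[C@](C)(OS(Cl)=O)CC[C@H]2C(C)(C)CCC[C@]12C | intermediate
5 | 13,14,15,16-tetranorlabd-8(17)-en-12-yl acetate | CC(=O)OCC[C@H]1C(=C)CC[C@H]2C(C)(C)CCC[C@]12C | intermediate
6 | 13,14,15,16-tetranorlabd-8(17)-en-12-ol | OCC[C@H]1C(=C)CC[C@H]2C(C)(C)CCC[C@]12C | intermediate
7 | 12-bromo-13,14,15,16-tetranorlabd-8(17)-ene | BrCC[C@H]1C(=C)CC[C@H]2C(C)(C)CCC[C@]12C | intermediate
8 | (S)-β-butyrolactone, (4S)-4-methyloxetan-2-one | C[C@H]1CC(=O)O1 | starting material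
9 | (13,14,15,16-tetranorlabd-8(17)-en-12-yl)magnesium bromide, formed in the flask | Br[Mg]CC[C@H]1C(=C)CC[C@H]2C(C)(C)CCC[C@]12C | intermediate
10 | trimethylsilyl (13S)-labd-8(17)-en-15-oate, formed in the flask | C[Si](C)(C)OC(=O)C[C@@H](C)CC[C@H]1C(=C)CC[C@H]2C(C)(C)CCC[C@]12C | intermediate
11 | (13S)-labd-8(17)-en-15-oic acid | OC(=O)C[C@@H](C)CC[C@H]1C(=C)CC[C@H]2C(C)(C)CCC[C@]12C | intermediate
12 | (13S)-labd-8(17)-en-15-ol | OCC[C@@H](C)CC[C@H]1C(=C)CC[C@H]2C(C)(C)CCC[C@]12C | intermediate
13 | (13S)-8α,17-epoxylabdan-15-ol | OCC[C@@H](C)CC[C@H]1[C@@]2(CO2)CC[C@H]3C(C)(C)CCC[C@]13C | intermediate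
14 | (13S)-labd-7-ene-15,17-diol | OCC[C@@H](C)CC[C@H]1C(CO)=CC[C@H]2C(C)(C)CCC[C@]12C | intermediate
15 | (13S)-labd-7-ene-15,17-diyl diacetate, (5S,9R,10S,13S) | CC(=O)OCC[C@@H](C)CC[C@H]1C(COC(C)=O)=CC[C@H]2C(C)(C)CCC[C@]12C | target

**Step count**

Total: 10 steps. Longest linear sequence: 10 steps (1 to 15); lactone 8 is used as bought and enters at step 6.

**Steps most likely to fail**

1. Step 6. What may go wrong: attack of the organometallic at the lactone carbonyl (acyl–oxygen cleavage) or base-induced β-elimination of the lactone. Both use up 9 without forming the C12–C13 bond, and SN2 at a secondary carbon is slow enough for them to compete. Fallback: it sets out from bromide 7 and keeps Grignard reagent 9, but changes the electrophile from an sp3 C–O carbon to a planar acceptor. Reagent 9 would be added to methyl (E)-but-2-enoate with CuI and Tol-BINAP in t-BuOMe at −40 °C (catalytic asymmetric conjugate addition), which should give methyl (13S)-labd-8(17)-en-15-oate F1. C13 is then set by the ligand: the Tol-BINAP enantiomer that delivers the alkyl group to the Re face of C13 would be used, its sense being checked first with a simple primary Grignard reagent. LiAlH4 reduction of F1 comes back to the route at alcohol 12.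

2. Step 9. What may go wrong: removal of the C9 proton instead of a C7 proton, which puts the double bond at C8=C9, or a Lewis-acid-induced hydride shift of the opened epoxide to a C8 aldehyde. Fallback: it sets out from alcohol 12 and avoids the epoxide. RhCl3·3H2O in EtOH at reflux should move the exocyclic double bond into ring B and give (13S)-labd-7-en-15-ol F2. Allylic hydroxylation of the C17 methyl group with SeO2 (cat.) and t-BuOOH in CH2Cl2 (ene reaction, then 2,3-sigmatropic shift, at the methyl on the more substituted alkene carbon because the other position there, C9, is tertiary and hindered) would follow. A NaBH4 treatment of the crude product would reduce any over-oxidised enal, and the sequence comes back at diol 14.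

3. Step 3. What may go wrong: loss of regiocontrol in the elimination, a ring proton at C7 or C9 being taken instead of a C17 proton after partial ionisation at C8, so that alkene isomers form that are hard to separate. Fallback: it sets out from monoacetate 3 and makes the ring isomer the intended intermediate. The crude elimination product would be isomerised with RhCl3·3H2O in EtOH so that exocyclic material converges on 13,14,15,16-tetranorlabd-7-en-12-yl acetate F3. The operations of steps 4 to 7 should then give in turn 13,14,15,16-tetranorlabd-7-en-12-ol F4, 12-bromo-13,14,15,16-tetranorlabd-7-ene F5, its Grignard reagent (13,14,15,16-tetranorlabd-7-en-12-yl)magnesium bromide F6 (not isolated), trimethylsilyl (13S)-labd-7-en-15-oate F7 (not isolated), (13S)-labd-7-en-15-oic acid F8 and (13S)-labd-7-en-15-ol F2. The SeO2/t-BuOOH hydroxylation described under the second fallback then comes back at diol 14.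

**Further compounds**

F1 | step 6 | methyl (13S)-labd-8(17)-en-15-oate | COC(=O)C[C@@H](C)CC[C@H]1C(=C)CC[C@H]2C(C)(C)CCC[C@]12C
F2 | step 9 | (13S)-labd-7-en-15-ol | OCC[C@@H](C)CC[C@H]1C(C)=CC[C@H]2C(C)(C)CCC[C@]12C
F3 | step 3 | 13,14,15,16-tetranorlabd-7-en-12-yl acetate | CC(=O)OCC[C@H]1C(C)=CC[C@H]2C(C)(C)CCC[C@]12C
F4 | step 3 | 13,14,15,16-tetranorlabd-7-en-12-ol | OCC[C@H]1C(C)=CC[C@H]2C(C)(C)CCC[C@]12C
F5 | step 3 | 12-bromo-13,14,15,16-tetranorlabd-7-ene | BrCC[C@H]1C(C)=CC[C@H]2C(C)(C)CCC[C@]12C
F6 | step 3 | (13,14,15,16-tetranorlabd-7-en-12-yl)magnesium bromide | Br[Mg]CC[C@H]1C(C)=CC[C@H]2C(C)(C)CCC[C@]12C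
F7 | step 3 | trimethylsilyl (13S)-labd-7-en-15-oate | C[Si](C)(C)OC(=O)C[C@@H](C)CC[C@H]1C(C)=CC[C@H]2C(C)(C)CCC[C@]12C
F8 | step 3 | (13S)-labd-7-en-15-oic acid | OC(=O)C[C@@H](C)CC[C@H]1C(C)=CC[C@H]2C(C)(C)CCC[C@]12C
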